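**Assumption:** the target is taken exactly as the SMILES gives it: (6S,7S,8S), with both ring double bonds cis in the ring (Z,Z). Atoms are labelled C1–C10 as in germacranes: C1=C10(Me), C4(Me)=C5, C6–OH, C7–i-Pr, C8–O-aroyl. PMB = 4-methoxybenzyl.

## Retrosynthetic overview

1. The ten-membered carbocycle (the only ring of the target) is closed last, at C1=C10, by ring-closing metathesis of an acyclic triene that already carries the protected aroyl ester on O8.
2. C8–C9 and the C8 carbinol come from a Felkin/1,3-anti Hosomi–Sakurai methallylation of an α-isopropyl-β-PMB-oxy aldehyde.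
3. C2–C3 and the Z C4=C5 olefin come from a [2,3]-Wittig–Still rearrangement of a stannylmethyl ether (key C–C bond), followed by a vinyl coupling that adds C1.
4. C5–C8 with the C6/C7 diad come from diethyl D-malate (C6 bought) and a Fráter–Seebach isopropylation (C7). A temporary 1,3-dioxane (first ring formed, step 3; opened, step 8) tells the three oxygens apart.

## Route

Step 1
Reactants: 1 diethyl (2R)-2-hydroxybutanedioate (diethyl D-malate)
Product: 3 diethyl (2R,3S)-2-hydroxy-3-(propan-2-yl)butanedioate, via dilithium alkoxide-enolate 2 (not isolated)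
Conditions: LiN(SiMe3)2 (2.2 equiv), THF, −78 → −20 °C; then i-PrI, DMPU, −78 → 0 °C
Reagents that add atoms: 2-iodopropane, CC(C)I
Why: Fráter–Seebach alkylation: the chelated alkoxide-enolate 2 is alkylated on the face away from the C5 ester group at the C6 carbinol carbon, so the purchased C6 centre sets C7 anti (2R,3S).

Step 2
Reactants: 3 diethyl (2R,3S)-2-hydroxy-3-(propan-2-yl)butanedioate
Product: 4 (2R,3R)-3-(propan-2-yl)butane-1,2,4-triol
Conditions: LiAlH4, THF, 0 °C → reflux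
Reagents that add atoms: none
Why: Hydride reduction of both esters to primary alcohols; no stereocentre is touched.

Step 3
Reactants: 4 (2R,3R)-3-(propan-2-yl)butane-1,2,4-triol
Product: 5 [(2R,4R,5R)-2-(4-methoxyphenyl)-5-(propan-2-yl)-1,3-dioxan-4-yl]methanol
Conditions: 4-MeOC6H4CH(OMe)2, PPTS (cat.), CH2Cl2, rt (equilibrating)
Reagents that add atoms: 4-methoxybenzaldehyde dimethyl acetal, COc1ccc(C(OC)OC)cc1
Why: Thermodynamic transacetalisation: arylidene acetals prefer the six-membered 1,3-dioxane (O6/O8) with aryl, CH2OH and i-Pr all equatorial, which fixes the acetal centre (2R) and leaves only the C5 hydroxyl free.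

Step 4
Reactants: 5 [(2R,4R,5R)-2-(4-methoxyphenyl)-5-(propan-2-yl)-1,3-dioxan-4-yl]methanol
Product: 7 1-[(2R,4R,5R)-2-(4-methoxyphenyl)-5-(propan-2-yl)-1,3-dioxan-4-yl]-2-methylprop-2-en-1-ol (both C5 epimers), via dioxane aldehyde 6 (not isolated)
Conditions: (COCl)2, DMSO, CH2Cl2, −78 °C; Et3N; then CH2=C(CH3)MgBr (excess), THF, −78 → 0 °C
Reagents that add atoms: isopropenylmagnesium bromide, C=C(C)[Mg]Br
Why: Swern oxidation with in-situ Grignard 1,2-addition, so the epimerisable α-alkoxy aldehyde 6 is never handled; the new carbinol centre forms unselectively and is destroyed in step 6.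

Step 5
Reactants: 7 1-[(2R,4R,5R)-2-(4-methoxyphenyl)-5-(propan-2-yl)-1,3-dioxan-4-yl]-2-methylprop-2-en-1-ol
Product: 8 tributyl[({1-[(2R,4R,5R)-2-(4-methoxyphenyl)-5-(propan-2-yl)-1,3-dioxan-4-yl]-2-methylprop-2-en-1-yl}oxy)methyl]stannane
Conditions: KH, 18-crown-6 (cat.), Bu3SnCH2I, THF, 0 °C → rt
Reagents that add atoms: (iodomethyl)tributylstannane, CCCC[Sn](CCCC)(CCCC)CI
Why: Williamson etherification of the potassium alkoxide with Still's iodomethylstannane.

Step 6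
Reactants: 8 tributyl[({1-[(2R,4R,5R)-2-(4-methoxyphenyl)-5-(propan-2-yl)-1,3-dioxan-4-yl]-2-methylprop-2-en-1-yl}oxy)methyl]stannane
Product: 11 (3Z)-4-[(2R,4S,5R)-2-(4-methoxyphenyl)-5-(propan-2-yl)-1,3-dioxan-4-yl]-3-methylbut-3-en-1-yl 4-methylbenzenesulfonate, via lithiomethyl ether 9 (not isolated), via lithium alkoxide 10 (not isolated)
Conditions: n-BuLi, THF, −78 °C; then TsCl, −78 → 0 °C
Reagents that add atoms: 4-methylbenzenesulfonyl chloride, Cc1ccc(cc1)S(=O)(=O)Cl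
Why: Tin–lithium exchange then [2,3]-Wittig–Still sigmatropic rearrangement forms C2–C3 and the C4=C5 olefin; the 2-methyl group forces the dioxanyl substituent pseudo-axial in the envelope transition state, which gives the Z olefin, and the alkoxide is trapped as the tosylate.

Step 7
Reactants: 11 (3Z)-4-[(2R,4S,5R)-2-(4-methoxyphenyl)-5-(propan-2-yl)-1,3-dioxan-4-yl]-3-methylbut-3-en-1-yl 4-methylbenzenesulfonate
Product: 12 (2R,4S,5R)-2-(4-methoxyphenyl)-4-[(1Z)-2-methylhexa-1,5-dien-1-yl]-5-(propan-2-yl)-1,3-dioxane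
Conditions: CH2=CHMgBr, CuI (10 mol %), THF, −30 → 0 °C
Reagents that add atoms: vinylmagnesium bromide, C=C[Mg]Br
Why: Copper-catalysed sp3–sp2 coupling of the primary tosylate with the vinyl Grignard reagent adds C1 as a terminal vinyl group without touching the Z olefin.

Step 8
Reactants: 12 (2R,4S,5R)-2-(4-methoxyphenyl)-4-[(1Z)-2-methylhexa-1,5-dien-1-yl]-5-(propan-2-yl)-1,3-dioxane
Product: 13 (2R,3S,4Z)-3-[(4-methoxyphenyl)methoxy]-5-methyl-2-(propan-2-yl)nona-4,8-dien-1-ol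
Conditions: i-Bu2AlH, CH2Cl2, −78 → 0 °C
Reagents that add atoms: none
Why: Regioselective reductive opening of the 4-methoxybenzylidene acetal: aluminium binds the less hindered primary oxygen (O8), so the PMB group stays on the secondary O6 and the C8 hydroxyl is freed.

Step 9
Reactants: 13 (2R,3S,4Z)-3-[(4-methoxyphenyl)methoxy]-5-methyl-2-(propan-2-yl)nona-4,8-dien-1-ol
Product: 14 (2S,3S,4Z)-3-[(4-methoxyphenyl)methoxy]-5-methyl-2-(propan-2-yl)nona-4,8-dienal
Conditions: Dess–Martin periodinane, NaHCO3, CH2Cl2, 0 °C → rt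
Reagents that add atoms: none
Why: Buffered Dess–Martin oxidation of the primary alcohol; the non-basic conditions keep the α-centre C7 intact.

Step 10
Reactants: 14 (2S,3S,4Z)-3-[(4-methoxyphenyl)methoxy]-5-methyl-2-(propan-2-yl)nona-4,8-dienal
Product: 15 (4S,5R,6S,7Z)-6-[(4-methoxyphenyl)methoxy]-2,8-dimethyl-5-(propan-2-yl)dodeca-1,7,11-trien-4-ol
Conditions: CH2=C(CH3)CH2SiMe3, BF3·OEt2, CH2Cl2, −78 °C
Reagents that add atoms: trimethyl(2-methylprop-2-en-1-yl)silane, C=C(C)C[Si](C)(C)C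
Why: Hosomi–Sakurai allylation through an open transition state: in this anti α,β-disubstituted β-alkoxy aldehyde, Felkin–Anh control (α-centre C7) and 1,3-anti induction (β-OPMB at C6) reinforce each other and place the new C8 hydroxyl syn to i-Pr and anti to O6 (8S).

Step 11
Reactants: 15 (4S,5R,6S,7Z)-6-[(4-methoxyphenyl)methoxy]-2,8-dimethyl-5-(propan-2-yl)dodeca-1,7,11-trien-4-ol
Product: 16 (4S,5R,6S,7Z)-6-[(4-methoxyphenyl)methoxy]-2,8-dimethyl-5-(propan-2-yl)dodeca-1,7,11-trien-4-yl 4-(acetyloxy)benzoate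
Conditions: 4-AcOC6H4COCl, pyridine, DMAP (cat.), CH2Cl2, 0 °C → rt
Reagents that add atoms: 4-(acetyloxy)benzoyl chloride, CC(=O)Oc1ccc(cc1)C(=O)Cl
Why: DMAP-catalysed acylation of the only free hydroxyl (O8) with retention at C8; the phenol is carried as its acetate.

Step 12
Reactants: 16 (4S,5R,6S,7Z)-6-[(4-methoxyphenyl)methoxy]-2,8-dimethyl-5-(propan-2-yl)dodeca-1,7,11-trien-4-yl 4-(acetyloxy)benzoate
Product: 17 (1S,3Z,7Z,9S,10R)-9-[(4-methoxyphenyl)methoxy]-3,7-dimethyl-10-(propan-2-yl)cyclodeca-3,7-dien-1-yl 4-(acetyloxy)benzoate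
Conditions: second-generation Grubbs catalyst RuCl2(=CHPh)(PCy3)(H2IMes) (10 mol %), toluene (1 mM), 80 °C
Reagents that add atoms: none
Why: Ring-closing metathesis starts at the monosubstituted vinyl group and closes onto the methallyl olefin (the only other olefin in reach would give a cyclobutene); in a ten-membered ring the cis olefin is about 3 kcal/mol more stable than the trans one, and a cis,trans-cyclodeca-1,5-diene is strongly strained, so C1=C10 should form Z.

Step 13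
Reactants: 17 (1S,3Z,7Z,9S,10R)-9-[(4-methoxyphenyl)methoxy]-3,7-dimethyl-10-(propan-2-yl)cyclodeca-3,7-dien-1-yl 4-(acetyloxy)benzoate
Product: 18 (1S,3Z,7Z,9S,10S)-9-hydroxy-3,7-dimethyl-10-(propan-2-yl)cyclodeca-3,7-dien-1-yl 4-(acetyloxy)benzoate
Conditions: DDQ (1.3 equiv), CH2Cl2/pH 7 phosphate buffer, 0 °C
Reagents that add atoms: none
Why: Oxidative cleavage of the PMB ether under buffered, neutral conditions that spare the acid-sensitive cyclodecadiene, the aryl acetate and the ester.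

Step 14
Reactants: 18 (1S,3Z,7Z,9S,10S)-9-hydroxy-3,7-dimethyl-10-(propan-2-yl)cyclodeca-3,7-dien-1-yl 4-(acetyloxy)benzoate
Product: 19 (1S,3Z,7Z,9S,10S)-9-hydroxy-3,7-dimethyl-10-(propan-2-yl)cyclodeca-3,7-dien-1-yl 4-hydroxybenzoate (target)
Conditions: K2CO3 (0.3 equiv), MeOH, 0 °C, 20 min
Reagents that add atoms: none
Why: Chemoselective methanolysis of the aryl acetate, which is far faster than attack on the hindered benzoate; the phenoxide that forms further deactivates the benzoate carbonyl towards methanolysis and O8→O6 migration.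

## Compound list

1 | diethyl (2R)-2-hydroxybutanedioate (diethyl D-malate) | CCOC(=O)[C@H](O)CC(=O)OCC | starting material
2 | dilithium alkoxide-enolate of 1 (E ester enolate at C7=C8, lithium alkoxide at C6) | [Li+].[Li+].CCO/C([O-])=C/[C@@H]([O-])C(=O)OCC | intermediate
3 | diethyl (2R,3S)-2-hydroxy-3-(propan-2-yl)butanedioate | CCOC(=O)[C@H](O)[C@H](C(C)C)C(=O)OCC | intermediate
4 | (2R,3R)-3-(propan-2-yl)butane-1,2,4-triol | OC[C@H](O)[C@H](C(C)C)CO | intermediate
5 | [(2R,4R,5R)-2-(4-methoxyphenyl)-5-(propan-2-yl)-1,3-dioxan-4-yl]methanol | OC[C@H](O[C@H](c1ccc(OC)cc1)OC2)[C@@H]2C(C)C | intermediate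
6 | (2R,4R,5R)-2-(4-methoxyphenyl)-5-(propan-2-yl)-1,3-dioxane-4-carbaldehyde | O=C[C@H](O[C@H](c1ccc(OC)cc1)OC2)[C@@H]2C(C)C | intermediate
7 | 1-[(2R,4R,5R)-2-(4-methoxyphenyl)-5-(propan-2-yl)-1,3-dioxan-4-yl]-2-methylprop-2-en-1-ol (both carbinol epimers) | C=C(C)C(O)[C@H](O[C@H](c1ccc(OC)cc1)OC2)[C@@H]2C(C)C | intermediate
8 | tributyl[({1-[(2R,4R,5R)-2-(4-methoxyphenyl)-5-(propan-2-yl)-1,3-dioxan-4-yl]-2-methylprop-2-en-1-yl}oxy)methyl]stannane | C=C(C)C(OC[Sn](CCCC)(CCCC)CCCC)[C@H](O[C@H](c1ccc(OC)cc1)OC2)[C@@H]2C(C)C | intermediate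
9 | [({1-[(2R,4R,5R)-2-(4-methoxyphenyl)-5-(propan-2-yl)-1,3-dioxan-4-yl]-2-methylprop-2-en-1-yl}oxy)methyl]lithium | [Li]COC(C(C)=C)[C@H](O[C@H](c1ccc(OC)cc1)OC2)[C@@H]2C(C)C | intermediate
10 | lithium (3Z)-4-[(2R,4S,5R)-2-(4-methoxyphenyl)-5-(propan-2-yl)-1,3-dioxan-4-yl]-3-methylbut-3-en-1-olate | [Li+].[O-]CC/C(C)=C\[C@H](O[C@H](c1ccc(OC)cc1)OC2)[C@@H]2C(C)C | intermediate
11 | (3Z)-4-[(2R,4S,5R)-2-(4-methoxyphenyl)-5-(propan-2-yl)-1,3-dioxan-4-yl]-3-methylbut-3-en-1-yl 4-methylbenzenesulfonate | Cc1ccc(cc1)S(=O)(=O)OCC/C(C)=C\[C@H](O[C@H](c1ccc(OC)cc1)OC2)[C@@H]2C(C)C | intermediate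
12 | (2R,4S,5R)-2-(4-methoxyphenyl)-4-[(1Z)-2-methylhexa-1,5-dien-1-yl]-5-(propan-2-yl)-1,3-dioxane | C=CCC/C(C)=C\[C@H](O[C@H](c1ccc(OC)cc1)OC2)[C@@H]2C(C)C | intermediate
13 | (2R,3S,4Z)-3-[(4-methoxyphenyl)methoxy]-5-methyl-2-(propan-2-yl)nona-4,8-dien-1-ol | C=CCC/C(C)=C\[C@H](OCc1ccc(OC)cc1)[C@H](C(C)C)CO | intermediate
14 | (2S,3S,4Z)-3-[(4-methoxyphenyl)methoxy]-5-methyl-2-(propan-2-yl)nona-4,8-dienal | C=CCC/C(C)=C\[C@H](OCc1ccc(OC)cc1)[C@H](C(C)C)C=O | intermediate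
15 | (4S,5R,6S,7Z)-6-[(4-methoxyphenyl)methoxy]-2,8-dimethyl-5-(propan-2-yl)dodeca-1,7,11-trien-4-ol | C=CCC/C(C)=C\[C@H](OCc1ccc(OC)cc1)[C@H](C(C)C)[C@@H](O)CC(C)=C | intermediate
16 | (4S,5R,6S,7Z)-6-[(4-methoxyphenyl)methoxy]-2,8-dimethyl-5-(propan-2-yl)dodeca-1,7,11-trien-4-yl 4-(acetyloxy)benzoate | C=CCC/C(C)=C\[C@H](OCc1ccc(OC)cc1)[C@H](C(C)C)[C@@H](OC(=O)c1ccc(OC(C)=O)cc1)CC(C)=C | intermediate
17 | (1S,3Z,7Z,9S,10R)-9-[(4-methoxyphenyl)methoxy]-3,7-dimethyl-10-(propan-2-yl)cyclodeca-3,7-dien-1-yl 4-(acetyloxy)benzoate | C/C1=C/[C@H](OCc2ccc(OC)cc2)[C@H](C(C)C)[C@@H](OC(=O)c2ccc(OC(C)=O)cc2)C/C(C)=C\CC1 | intermediate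
18 | (1S,3Z,7Z,9S,10S)-9-hydroxy-3,7-dimethyl-10-(propan-2-yl)cyclodeca-3,7-dien-1-yl 4-(acetyloxy)benzoate | C/C1=C/[C@H](O)[C@H](C(C)C)[C@@H](OC(=O)c2ccc(OC(C)=O)cc2)C/C(C)=C\CC1 | intermediate
19 | (1S,3Z,7Z,9S,10S)-9-hydroxy-3,7-dimethyl-10-(propan-2-yl)cyclodeca-3,7-dien-1-yl 4-hydroxybenzoate | C/C1=C/[C@H](O)[C@H](C(C)C)[C@@H](OC(=O)c2ccc(O)cc2)C/C(C)=C\CC1 | target

## Step count and risks

Total step count: 14 (steps 4 and 6 are one-pot, two-stage operations).
Longest linear sequence: 14 steps (1 → 19); the route is fully linear.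

The three steps most likely to fail:

**Step 1 (alkylation with a secondary iodide).** 2-Iodopropane may mainly suffer elimination, so conversion can be low. The fallback brings isopropyl in as the nucleophile. It does not start from a numbered compound of the route: it replaces 1 (and 2) by the purchased L-tartrate-derived epoxide diethyl (2R,3R)-oxirane-2,3-dicarboxylate F1. Treatment with i-PrMgCl and CuBr·SMe2 (10 mol %) in THF at −40 °C opens the C2-symmetric epoxide by SN2 attack with inversion at either (equivalent) carbon and gives 3 directly, where the route is rejoined.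

**Step 10 (facial selectivity at C8).** With an α-isopropyl group as large as the β-carbon, the Felkin preference may be weak or reversed. The fallback sets out from aldehyde 14 and deliberately makes the other epimer. Chelation-controlled methallylation (CH2=C(CH3)CH2SnBu3, MgBr2·OEt2, CH2Cl2, −20 °C; the aldehyde and the PMB-ether oxygen are bridged by magnesium and attack comes anti to i-Pr) gives (4R,5R,6S,7Z)-6-[(4-methoxyphenyl)methoxy]-2,8-dimethyl-5-(propan-2-yl)dodeca-1,7,11-trien-4-ol F2. Mitsunobu esterification of F2 with 4-acetoxybenzoic acid (PPh3, DIAD, toluene, 0 °C → rt) inverts C8 and gives 16, where the route is rejoined. Any F2 formed in the main step can be converged in the same way.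

**Step 12 (ten-membered ring closure).** Oligomerisation or failure of the crowded triene 16 to reach a closing conformation is the main danger. The fallback sets out from alcohol 15 and closes the ring with an sp2 carbon at C8 and without the aroyloxy group:
- Dess–Martin oxidation gives (5S,6S,7Z)-6-[(4-methoxyphenyl)methoxy]-2,8-dimethyl-5-(propan-2-yl)dodeca-1,7,11-trien-4-one F3.
- Ring-closing metathesis under the conditions of step 12 gives (2S,3S,4Z,8Z)-3-[(4-methoxyphenyl)methoxy]-5,9-dimethyl-2-(propan-2-yl)cyclodeca-4,8-dien-1-one F4.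
- Reduction with NaBH4/CeCl3·7H2O (MeOH, −40 °C) gives (1S,3Z,7Z,9S,10R)-9-[(4-methoxyphenyl)methoxy]-3,7-dimethyl-10-(propan-2-yl)cyclodeca-3,7-dien-1-ol F5 and/or its C8 epimer (1R,3Z,7Z,9S,10R)-9-[(4-methoxyphenyl)methoxy]-3,7-dimethyl-10-(propan-2-yl)cyclodeca-3,7-dien-1-ol F6.
- F5 is acylated with 4-(acetyloxy)benzoyl chloride as in step 11 (retention); F6 is esterified with 4-acetoxybenzoic acid under Mitsunobu conditions (inversion). Both give 17, where the route is rejoined.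

## Further compounds

F1 | step 1 | diethyl (2R,3R)-oxirane-2,3-dicarboxylate | CCOC(=O)[C@@H]1O[C@H]1C(=O)OCC
F2 | step 10 | (4R,5R,6S,7Z)-6-[(4-methoxyphenyl)methoxy]-2,8-dimethyl-5-(propan-2-yl)dodeca-1,7,11-trien-4-ol | C=CCC/C(C)=C\[C@H](OCc1ccc(OC)cc1)[C@H](C(C)C)[C@H](O)CC(C)=C
F3 | step 12 | (5S,6S,7Z)-6-[(4-methoxyphenyl)methoxy]-2,8-dimethyl-5-(propan-2-yl)dodeca-1,7,11-trien-4-one | C=CCC/C(C)=C\[C@H](OCc1ccc(OC)cc1)[C@H](C(C)C)C(=O)CC(C)=C
F4 | step 12 | (2S,3S,4Z,8Z)-3-[(4-methoxyphenyl)methoxy]-5,9-dimethyl-2-(propan-2-yl)cyclodeca-4,8-dien-1-one | C/C1=C/[C@H](OCc2ccc(OC)cc2)[C@H](C(C)C)C(=O)C/C(C)=C\CC1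
F5 | step 12 | (1S,3Z,7Z,9S,10R)-9-[(4-methoxyphenyl)methoxy]-3,7-dimethyl-10-(propan-2-yl)cyclodeca-3,7-dien-1-ol | C/C1=C/[C@H](OCc2ccc(OC)cc2)[C@H](C(C)C)[C@@H](O)C/C(C)=C\CC1
F6 | step 12 | (1R,3Z,7Z,9S,10R)-9-[(4-methoxyphenyl)methoxy]-3,7-dimethyl-10-(propan-2-yl)cyclodeca-3,7-dien-1-ol | C/C1=C/[C@H](OCc2ccc(OC)cc2)[C@H](C(C)C)[C@H](O)C/C(C)=C\CC1
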